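Two questions stand on this flask: when it holds most X, and how much.

| setting | ash | flask |
|---|---|---|
| Z | 5 mM | 10 mM |
| Q | 20 µM | 20 µM |
| remark | run made earlier |  |
| time |  | 15 d |

ash run (percent of the Z charged)

| time / d | X / % | Z / % |
|---|---|---|
| 0.333 | 48.2 | 44.2 |
| 0.500 | 56.9 | 29.3 |
| 0.833 | 64.5 | 12.5 |
| 1.25 | 65.3 | 4.0 |
| 2.08 | 61.4 | 0.9 |
| 3.00 | 58.8 | 0 |
| 5.00 | 57.2 | 0 |

(each reading ± 0.5 percentage points)

- in percentages every species weighs as the Z in it: one J counts as two
- for X the E are counted in
- as a solid, counted per litre of solution: E
- the earlier runs were read with a standard deviation of 0.5 percentage points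
- steps thought possible: Z + X -> J; Z + Q -> D; E <-> X; X + Q <-> G + Q; D -> Q + X

- time, not beyond 15 d, at which the flask holds most X
- the amount of X, in percent of the Z charged, at that time

I read a ladder of time scales from the ash run. On the first rung Z disappears with a half-life of 0.283 d. On the next, X sinks after its top towards its last reading with a half-life of 0.661 d, slower than Z goes, so X climbs first and falls later.

The third rung needs a ratio. Dividing the rate of Z + X by the rate of Z + Q removes both time and Z and leaves a selectivity factor times dissolved X. Z's rate constant rises from 2.45 /d in the first window to 2.53 /d in the next, while X, taken midway between each window's end readings, rises by 1.61 mM. That gives the side-path factor, the rise in rate constant per mM of X over the catalysed rate constant: 0.0188 /mM, a rough reading given the scatter.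

With X midway to the ash top reading, at 3.27 mM in this flask, the ratio is 0.0613. This puts Z's half-life by the side path at 4.61 d, longer than the half-life of the second rung. Each event takes one Z and one X, so I expect J at 11.5%, against 5.95% for the ash run. I therefore commit to a top of 59.7%, near 1.25 d, as Q is unchanged.

The forecast gives 1.2 d (0.9 d to 2 d) and 58% (53% to 64%), lower than my top, on this ground: “At 10 mM the J step doubles relative to the catalysed step”.

The flask reaches its most X at 1.03 d, with 61.5%.

    Z + X → J (k = 0.0403 /M/min)
    Z + Q → D (k = 83.6 /M/min)
    E ⇌ X, rate k3*(cs3 - [X]) while solid is left; crystals form when [X] > cs3 (solubility = 5.60 mM, k = 0.0276 /min)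
    X + Q ⇌ G + Q, rate k4*[Q]*[X] forward; the back reaction follows from the equilibrium constant (K = 0.563, k = 18.2 /M/min)
    D → Q + X (k = 25.7 /min)

Without the step from X to G, the highest X in the flask is 82.9% instead of 61.5%. J reckoned with the side-path factor comes to 11.5%, less than the 16.5% at the end of the flask. For the neighbour with 0.0050 mM of Q, the factor scaled by Q and that neighbour's top of 43.2% give 27.9% of J, and that neighbour ends with 42.8%.

The readings are calculated with made-up constants; noise was put on by code.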